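**Strategy.** Everything rests on breaking the ring bond C3–C4 of the cyclohexenone. C4 carries the hydroxyl and lies next to the C2=C3 double bond of the methoxy enone, so this bond can be made by adding a C3 alkenyl-metal to a C4 aldehyde. A nickel/chromium-mediated Nozaki–Hiyama–Kishi cyclisation does this in the last step: it closes the six-membered ring, creates the C4 carbinol and gives the target without protecting groups. Its precursor is an open-chain γ-keto aldehyde whose C1 ketone bears an (E)-β-iodo-α-methoxyvinyl group (C2, C3), with the C6 methyl and C5 farnesyl centres already in place. C1, C6, C5 and C4 derive from (R)-methylsuccinate.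

Key step: step 8

Remark: ring numbering C1 (C=O), C2 (OMe), C3, C4 (OH), C5 (farnesyl), C6 (CH3) is kept for the open-chain compounds; "farnesyl" means (2E,6E)-3,7,11-trimethyldodeca-2,6,10-trien-1-yl; the target is (4R,5R,6R), with 4-OH cis to farnesyl and farnesyl trans to methyl.
Assumption: methoxyacetylene is made (step 3) and not bought, and the two C4 epimers from step 8 can be separated by chromatography.

Step 1
Reactants: 1 (R)-2-methylsuccinic acid 4-methyl ester; 2 (2E,6E)-farnesyl bromide
Product: 4 (2R,3R)-3-farnesyl-2-methylsuccinic acid 4-methyl ester, via dilithium carboxylate enolate 3 (not isolated)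
Conditions: LDA (2.2 equiv), THF, −78 °C; then 2 (1.1 equiv), −78 → −20 °C; cold 1 M HCl
Reagents that add atoms: none
Why: Two equivalents of LDA give the carboxylate/ester-enolate dianion without removing the C6–H next to the carboxylate, and SN2 alkylation by the allylic bromide should occur on the enolate face opposite the solvated lithium carboxylate (C6–H eclipsing the enolate), which sets C5 as R (dianion alkylation of a succinic half-ester).

Step 2
Reactants: 4 (2R,3R)-3-farnesyl-2-methylsuccinic acid 4-methyl ester
Product: 6 (3R,4R)-4-farnesyl-3-methyldihydrofuran-2(3H)-one (trans-lactone), via hydroxy acid 5 (not isolated)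
Conditions: LiBH4 (3 equiv), THF, 0 °C → rt; then 1 M HCl, rt
Reagents that add atoms: none
Why: Lithium borohydride reduces the methyl ester but not the lithium carboxylate, and the γ-hydroxy acid lactonises on acidification without touching C5 or C6 (chemoselective ester reduction and lactonisation); any cis-lactone carried over from step 1 is removed here by chromatography.

Step 3
Reactants: 7 chloroacetaldehyde dimethyl acetal
Product: 9 methoxyacetylene, via sodium methoxyacetylide 8 (not isolated)
Conditions: NaNH2 (3 equiv), liq. NH3, −33 °C; then cold aq. NaCl, distil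
Reagents that add atoms: none
Why: Sodium amide removes methanol and then hydrogen chloride from the chloroacetal and deprotonates the alkyne formed, and the aqueous quench releases the volatile ynol ether (double β-elimination).

Step 4
Reactants: 9 methoxyacetylene; 10 hexamethylditin
Product: 11 (Z)-1-methoxy-1,2-bis(trimethylstannyl)ethene
Conditions: Pd(PPh3)4 (2 mol %), THF, rt → 50 °C, sealed vessel
Reagents that add atoms: none
Why: Pd(0) inserts into the Sn–Sn bond and delivers both tin atoms to the same face of the alkyne (syn bis-stannylation of a 1-alkoxyalkyne), which fixes the two tin atoms cis.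

Step 5
Reactants: 11 (Z)-1-methoxy-1,2-bis(trimethylstannyl)ethene; 6 (3R,4R)-4-farnesyl-3-methyldihydrofuran-2(3H)-one
Product: 14 (1E,4R,5R)-5-farnesyl-6-hydroxy-2-methoxy-4-methyl-1-(trimethylstannyl)hex-1-en-3-one, via alkenyllithium 12 (not isolated), via lithium lactolate 13 (not isolated)
Conditions: 11 (1.3 equiv), MeLi (1.25 equiv), THF, −78 °C; then 6, −78 °C; sat. aq. NH4Cl at −78 °C; crude product taken on
Reagents that add atoms: none
Why: Methyllithium should exchange only the tin on the oxygen-bearing carbon (tin–lithium exchange with retention, favoured by O–Li coordination and the inductively stabilised α-alkoxyalkenyl anion), and the alkenyllithium adds once to the lactone because the lithium lactolate persists at −78 °C until the quench (acylation of an organolithium by a lactone), leaving tin cis to C1.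

Step 6
Reactants: 14 (1E,4R,5R)-5-farnesyl-6-hydroxy-2-methoxy-4-methyl-1-(trimethylstannyl)hex-1-en-3-one
Product: 15 (1E,4R,5R)-5-farnesyl-6-hydroxy-1-iodo-2-methoxy-4-methylhex-1-en-3-one
Conditions: I2 (1.0 equiv), CH2Cl2, −78 → 0 °C, dark
Reagents that add atoms: iodine, II
Why: Iododestannylation is an ipso substitution with retention of alkene geometry, and the enol-ether-activated C3–Sn bond should consume one equivalent of iodine at low temperature faster than the trisubstituted alkenes or the free alcohol can react, so iodine ends cis to C1.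

Step 7
Reactants: 15 (1E,4R,5R)-5-farnesyl-6-hydroxy-1-iodo-2-methoxy-4-methylhex-1-en-3-one
Product: 16 (2R,3R,5E)-2-farnesyl-6-iodo-5-methoxy-3-methyl-4-oxohex-5-enal
Conditions: Dess–Martin periodinane (1.3 equiv), NaHCO3, CH2Cl2, 0 °C → rt; used at once
Reagents that add atoms: none
Why: Buffered Dess–Martin oxidation converts the primary alcohol into the aldehyde under near-neutral conditions that should neither epimerise C5 or C6 nor disturb the iodoalkene, the enol ether and the triene.

Step 8
Reactants: 16 (2R,3R,5E)-2-farnesyl-6-iodo-5-methoxy-3-methyl-4-oxohex-5-enal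
Product: 18 (4R,5R,6R)-5-farnesyl-4-hydroxy-2-methoxy-6-methylcyclohex-2-en-1-one (target), via alkenylchromium(III) species 17 (not isolated)
Conditions: CrCl2 (6 equiv), NiCl2 (0.1 equiv), degassed DMSO/THF, rt, 0.01 M
Reagents that add atoms: none
Why: Ni(0), generated from NiCl2 by Cr(II), undergoes oxidative addition at the C3–I bond; transmetallation then places C3 on chromium(III) (two Cr(II) are consumed overall), and this alkenylchromium species 17 attacks the C4 aldehyde, giving the C4 carbinol after hydrolysis of the chromium alkoxide. The closest known reaction type is the intramolecular Nozaki–Hiyama–Kishi coupling of β-iodo enones and β-iodo acrylates with aldehydes. The cyclohexenone ring closes by 6-exo-trig attack of C3 on the C4 carbonyl, which is possible only because iodine, and hence the metal, sits cis to C1 on the C2=C3 bond. The new C4 centre is governed by the neighbouring C5 centre alone (1,2-induction within a half-chair); the 4R alcohol requires the aldehyde oxygen on the ring face cis to the farnesyl group, a bias expected to be weak, so both C4 epimers should form and the 4R isomer 18 is separated by chromatography. Chemoselectivity is secured because alkenylchromium reagents add to aldehydes far faster than to ketones and the substrate's own ketone lies out of reach of C3. Because no acid or base is present, C5 and C6 should not epimerise, and the enol ether and the three trisubstituted alkenes are inert to the Cr/Ni system.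

**Compound list**

1 | (R)-2-methylsuccinic acid 4-methyl ester | C[C@H](CC(=O)OC)C(=O)O | starting material
2 | (2E,6E)-farnesyl bromide | CC(C)=CCC/C(C)=C/CC/C(C)=C/CBr | starting material
3 | dilithium carboxylate ester-enolate of 1 | C[C@H](C=C([O-])OC)C(=O)[O-].[Li+].[Li+] | intermediate
4 | (2R,3R)-3-farnesyl-2-methylsuccinic acid 4-methyl ester | C[C@H]([C@@H](C/C=C(\C)CC/C=C(\C)CCC=C(C)C)C(=O)OC)C(=O)O | intermediate
5 | (2R,3R)-3-farnesyl-4-hydroxy-2-methylbutanoic acid | C[C@H]([C@@H](C/C=C(\C)CC/C=C(\C)CCC=C(C)C)CO)C(=O)O | intermediate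
6 | (3R,4R)-4-farnesyl-3-methyldihydrofuran-2(3H)-one (trans) | O=C1OC[C@H](C/C=C(\C)CC/C=C(\C)CCC=C(C)C)[C@H]1C | intermediate
7 | chloroacetaldehyde dimethyl acetal | COC(CCl)OC | starting material
8 | sodium methoxyacetylide | COC#[C-].[Na+] | intermediate
9 | methoxyacetylene | COC#C | intermediate
10 | hexamethylditin | C[Sn](C)(C)[Sn](C)(C)C | starting material
11 | (Z)-1-methoxy-1,2-bis(trimethylstannyl)ethene | CO/C(=C/[Sn](C)(C)C)[Sn](C)(C)C | intermediate
12 | (E)-1-lithio-1-methoxy-2-(trimethylstannyl)ethene (Li cis to Sn) | CO/C([Li])=C/[Sn](C)(C)C | intermediate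
13 | lithium lactolate from addition of 12 to the carbonyl of 6 (C1 epimers) | [Li+].[O-]C1(OC[C@H](C/C=C(\C)CC/C=C(\C)CCC=C(C)C)[C@H]1C)/C(OC)=C\[Sn](C)(C)C | intermediate
14 | (1E,4R,5R)-5-farnesyl-6-hydroxy-2-methoxy-4-methyl-1-(trimethylstannyl)hex-1-en-3-one | OC[C@H](C/C=C(\C)CC/C=C(\C)CCC=C(C)C)[C@@H](C)C(=O)/C(OC)=C\[Sn](C)(C)C | intermediate
15 | (1E,4R,5R)-5-farnesyl-6-hydroxy-1-iodo-2-methoxy-4-methylhex-1-en-3-one | OC[C@H](C/C=C(\C)CC/C=C(\C)CCC=C(C)C)[C@@H](C)C(=O)/C(OC)=C\I | intermediate
16 | (2R,3R,5E)-2-farnesyl-6-iodo-5-methoxy-3-methyl-4-oxohex-5-enal | O=C[C@H](C/C=C(\C)CC/C=C(\C)CCC=C(C)C)[C@@H](C)C(=O)/C(OC)=C\I | intermediate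
17 | alkenylchromium(III) dichloride formed from 16 at C3 | O=C[C@H](C/C=C(\C)CC/C=C(\C)CCC=C(C)C)[C@@H](C)C(=O)/C(OC)=C\[Cr](Cl)Cl | intermediate
18 | (4R,5R,6R)-5-farnesyl-4-hydroxy-2-methoxy-6-methylcyclohex-2-en-1-one | COC1=C[C@H](O)[C@H](C/C=C(\C)CC/C=C(\C)CCC=C(C)C)[C@@H](C)C1=O | target

**Step count.** Total: 8 steps. Longest linear sequence: 6 steps (steps 1, 2, 5, 6, 7, 8, from 1); the tin reagent 11 is made in a 2-step side branch (steps 3 and 4).

**Steps most likely to fail**

Step 8 — poor facial selectivity at the C4 aldehyde: the chromium-bound oxygen may prefer the pseudo-equatorial site of the half-chair with C5 and C6 substituents equatorial, which leads mainly to the C4 epimer. Fallback: starting again from 16, the cyclisation is run unchanged and the (4S,5R,6R)-5-farnesyl-4-hydroxy-2-methoxy-6-methylcyclohex-2-en-1-one F1 is isolated. Mitsunobu esterification (4-nitrobenzoic acid, PPh3, DIAD, THF, 0 °C) inverts C4 by SN2 displacement to the (4R,5R,6R)-4-(4-nitrobenzoyloxy) enone F2. Methanolysis (K2CO3, MeOH, 0 °C) then releases 18.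

Step 5 — loss of control in the addition to the lactone: the lactolate may collapse before the quench so that a second alkenyllithium adds, or the organolithium may deprotonate C6 in place of adding. Fallback: from 6, DIBAL-H (CH2Cl2, −78 °C) gives the lactol (3R,4R)-4-farnesyl-3-methyltetrahydrofuran-2-ol F3. This reacts through its hydroxy aldehyde form with two equivalents of 12 (THF, −78 → −20 °C) and can take up only one alkenyl group, giving (2R,3R,5E)-2-farnesyl-5-methoxy-3-methyl-6-(trimethylstannyl)hex-5-ene-1,4-diol F4 (both epimers at the new carbinol). MnO2 (CH2Cl2, rt) oxidises only the allylic secondary alcohol and returns to 14.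

Step 1 — insufficient selectivity in the dianion alkylation, which would leave the C5 epimer. Fallback: from 2, C5 is set by an oxazolidinone auxiliary and the methyl group is introduced last.
- The imide tert-butyl 4-[(4R)-4-benzyl-2-oxo-1,3-oxazolidin-3-yl]-4-oxobutanoate F5 is made from mono-tert-butyl succinate and (R)-4-benzyl-2-oxazolidinone through the pivaloyl mixed anhydride.
- F5 is deprotonated with NaHMDS (THF, −78 °C) and alkylated with 2 on the face away from the benzyl group, to give tert-butyl (3R)-4-[(4R)-4-benzyl-2-oxo-1,3-oxazolidin-3-yl]-3-farnesyl-4-oxobutanoate F6.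
- LiBH4 (THF/MeOH, 0 °C) removes the auxiliary and gives tert-butyl (3R)-3-farnesyl-4-hydroxybutanoate F7.
- Catalytic KOt-Bu in THF closes F7 to (4R)-4-farnesyldihydrofuran-2(3H)-one F8.
- LDA then MeI (THF, −78 °C) methylates the lactone enolate anti to the farnesyl group and returns to 6.

**Further compounds**

F1 | step 8 | (4S,5R,6R)-5-farnesyl-4-hydroxy-2-methoxy-6-methylcyclohex-2-en-1-one | COC1=C[C@@H](O)[C@H](C/C=C(\C)CC/C=C(\C)CCC=C(C)C)[C@@H](C)C1=O
F2 | step 8 | (4R,5R,6R)-5-farnesyl-2-methoxy-6-methyl-4-(4-nitrobenzoyloxy)cyclohex-2-en-1-one | COC1=C[C@H](OC(=O)c2ccc(cc2)[N+](=O)[O-])[C@H](C/C=C(\C)CC/C=C(\C)CCC=C(C)C)[C@@H](C)C1=O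
F3 | step 5 | (3R,4R)-4-farnesyl-3-methyltetrahydrofuran-2-ol (anomers) | OC1OC[C@H](C/C=C(\C)CC/C=C(\C)CCC=C(C)C)[C@H]1C
F4 | step 5 | (2R,3R,5E)-2-farnesyl-5-methoxy-3-methyl-6-(trimethylstannyl)hex-5-ene-1,4-diol (carbinol epimers) | OC[C@H](C/C=C(\C)CC/C=C(\C)CCC=C(C)C)[C@@H](C)C(O)/C(OC)=C\[Sn](C)(C)C
F5 | step 1 | tert-butyl 4-[(4R)-4-benzyl-2-oxo-1,3-oxazolidin-3-yl]-4-oxobutanoate | CC(C)(C)OC(=O)CCC(=O)N1[C@H](Cc2ccccc2)COC1=O
F6 | step 1 | tert-butyl (3R)-4-[(4R)-4-benzyl-2-oxo-1,3-oxazolidin-3-yl]-3-farnesyl-4-oxobutanoate | CC(C)(C)OC(=O)C[C@@H](C/C=C(\C)CC/C=C(\C)CCC=C(C)C)C(=O)N1[C@H](Cc2ccccc2)COC1=O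
F7 | step 1 | tert-butyl (3R)-3-farnesyl-4-hydroxybutanoate | CC(C)(C)OC(=O)C[C@@H](C/C=C(\C)CC/C=C(\C)CCC=C(C)C)CO
F8 | step 1 | (4R)-4-farnesyldihydrofuran-2(3H)-one | O=C1C[C@@H](C/C=C(\C)CC/C=C(\C)CCC=C(C)C)CO1
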